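(The rate constants were drawn at random within sensible limits, and the outcome is calculated.)

The growth step turned a living end into a living end, so in this flask the count of chains, L, once begun, was conserved, and I reckoned the rate of growth around that invariant.

free monomer 21 mM; protic impurity 0.420 mM; initiator 99 µM; time 20 min

- whether the average number of monomer units in a chain (chains begun, living or dead) reaches 60 by 20 min (no / yes)
- average number of monomer units in a chain (chains begun, living or dead) at 20 min

- two of one species on the left: rate k times its square, two consumed each time
- the average divides the monomer in chains by the number of chains begun, living and dead together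
- run time (flask): 20 min

    free monomer + initiator → living end + monomer in chains (k1 = 14 M⁻¹ s⁻¹)
    free monomer + living end → monomer in chains + living end, rate k2*[living end]*[free monomer] (k2 = 19 M⁻¹ s⁻¹)
    2 initiator → spent initiator (k3 = 31 M⁻¹ s⁻¹)
    protic impurity + free monomer → quenched substrate (k4 = 4.2 M⁻¹ s⁻¹)
    monomer in chains → over-reaction product (k5 = 9.3 × 10⁻⁶ s⁻¹)

An initiator met free monomer at 0.294 s⁻¹ and the second initiator of self-loss at 0.00614 s⁻¹, faster by far, so I took L as the charge of initiator. With growth constant k = 19 M⁻¹ s⁻¹, the rate into chains on the full charge of free monomer began at 2.37 mM min⁻¹.

Two things slowed it. The protic impurity had a half-life of 0.13 min, short against the run, and took free monomer one for one, a factor of 0.980, which left a starting rate of 2.32 mM min⁻¹. The free monomer then fell pseudo-first-order with constant kL, so with x = kLt, here 2.26, I replaced the curve by its mean. The mean-rate factor φ, the mean rate over the time t divided by the starting rate, is one minus e to the minus x, over x, and came to 0.397. Monomer in chains had a half-life of 21 h by over-reaction, much longer than the run, so I dropped that loss. Mean rate times time, per chain, gave me 186 units, more than the length asked, so my answer was yes.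

The forecast answered yes with 186 units, the same length as mine, on this ground: “Initiation finishes within seconds and beats initiator self-loss”.

The flask gave yes and 186 units at 20 min.

The living end read 0.0980 mM at 2.00 min and 0.0980 mM at 20.0 min. For the shorter time of 10.0 min, x was 1.13 and φ rose to 0.599, which gave 141 units per chain. The flask at 10.0 min stood at 141 units.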